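1. At 0.333 min the alder flask shows starting material down to 1.2% but product only at 40.3%, so 58.5% of the charge sits in a form you cannot read.

the same everywhere: starting material 0.035 M; reagent 0.175 M; radical scavenger 0.16 mM

| run | initiator | remark | time |
|---|---|---|---|
| alder | 0.93 mM | run made earlier |  |
| oak | 4.7 mM | run made earlier |  |
| midnight | 1.7 mM |  | 4.0 min |
| autumn | 6.0 mM |  | 2.5 min |

| run | time / min | product / % | starting material / % |
|---|---|---|---|
| alder | 0.333 | 40.3 | 1.2 |
| alder | 0.667 | 56.7 | 0.4 |
| alder | 1.50 | 78.6 | 0.3 |
| alder | 4.00 | 96.8 | 0.7 |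
| oak | 1.00 | 90.5 | 0.6 |
| oak | 2.00 | 97.3 | 1.0 |
| oak | 3.00 | 98.3 | 0 |
| oak | 4.00 | 99.2 | 0.1 |

(readings scatter by 0.5 percentage points)



- which one finishes higher in amount of product, in percent of the starting material charged ("neither" within 2 percentage points) (midnight / autumn / neither)
- amount of product at the end, in percent of the starting material charged, midnight
- amount of product at the end, in percent of the starting material charged, autumn

2. Watch one concentration, [gap], the charge less the product. In oak it falls from 9.50% to 2.70% between 1.00 min and 2.00 min. Read as pseudo-first-order, this gives the closing constant, the fall of ln[gap] per minute: 1.26 min⁻¹, a reading with its scatter.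
3. My reckoning for autumn: I assume oak's constant holds at autumn's [initiator] of 6.0 mM. Carrying oak's gap from 2.00 min to 2.5 min gives product of 98.6%.
4. Midnight's [initiator] of 1.7 mM lies between alder's and oak's, so I place it between their 96.8% and 99.2% at 4.0 min. Autumn stands 1.8 percentage points above the first and 0.60 points below the second, inside the margin of 2 points, so I expect neither to win.
5. Do not stop early: oak's gap shrank 3.52-fold in that one minute.
6. The forecast says neither, with 98.1% for midnight and 98.3% for autumn: “Autumn's higher initiator roughly offsets midnight's longer time”.

The simulation gives neither, with 98.4% for midnight and 97.8% for autumn.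

    2 first chain carrier → ended chains B (k = 1.00 × 10⁹ M⁻¹ s⁻¹)
    starting material + by-product ⇌ idle adduct, settled at all times (K = 22.0 M⁻¹)
    reagent + first chain carrier ⇌ product + second chain carrier (K = 1.00, k = 1.02 × 10⁶ M⁻¹ s⁻¹)
    2 second chain carrier → ended chains A (k = 1.10 × 10⁹ M⁻¹ s⁻¹)
    starting material + second chain carrier → by-product + first chain carrier (k = 6.70 × 10⁶ M⁻¹ s⁻¹)
    starting material + initiating radical → capped initiator + first chain carrier (k = 2.44 × 10⁷ M⁻¹ s⁻¹)
    starting material ⇌ dormant form (K = 6.43, k = 0.123 s⁻¹)
    initiator → 2 initiating radical (k = 0.0101 s⁻¹)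
    second chain carrier + radical scavenger → ended chains C (k = 1.26 × 10⁹ M⁻¹ s⁻¹)

Autumn ends 0.80 points below my reckoning. Its neighbour, the autumn flask read at 1.0 min, holds product at 92.2% and dormant form at 7.13%. Carried to 2.5 min with the closing constant, that product becomes 98.8% against 97.8%, and that dormant form becomes 1.08% against 1.27%. Left until 25.0 min, autumn stands at 99.0%.

(The runs were computed for substances that don't exist; scatter was added.)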